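## Retrosynthetic overview

1. The target is (2S)-8-geranyl-7-O-geranylnaringenin. The last operations are global desilylation, a copper hydride asymmetric 1,4-reduction of a flavone (sets C2) and 7-O-geranylation.
2. Feature used: C4 is a lone carbonyl carbon between C4a of ring A and the C3–C2 unit that carries ring B. Ring C (O1, C2, C3, C4) is therefore cut at C4a–C4, C4–C3 and O1–C2 into ortho-iodophenol 8, carbon monoxide 14 and arylacetylene 13.
3. Ring A comes from phloroglucinol. A TIPS ether marks the future O5, two MOM groups direct lithiation to the future C8 for C-geranylation, and after MOM removal the symmetric diol is mono-iodinated (its two free ring positions are equivalent).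
4. The iodophenol enters the key step with the future O7 free and O5 silylated, so only the hydroxyl ortho to iodine and next to the geranyl carbon can close. The allylic 7-O-geranyl ether is attached afterwards, so it never meets zerovalent palladium and amine.
5. Ring order: rings A and B are bought as arenes and ring C is the only ring formed (step 9). The route is convergent, with 5 + 3 steps before the key step and 3 after.

Key step: step 9

Abbreviations: geranyl = (2E)-3,7-dimethylocta-2,6-dien-1-yl; TIPS = triisopropylsilyl; MOM = methoxymethyl. Flavonoid positions are O1, C2, C3, C4, C4a, C5–C8, C8a, with ring B primed.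

Assumption: (S)-DTBM-SEGPHOS is taken to deliver hydride to the C2 face that gives (2S), by analogy with β,β-disubstituted cyclic enones. This sense is uncertain and is to be confirmed on first use (chiral HPLC, CD); the (R)-ligand is used instead if it is reversed.

## Route

Step 1
Reactants: 1 phloroglucinol
Product: 2 5-(triisopropylsilyloxy)benzene-1,3-diol
Conditions: 1 (3 equiv), TIPSCl (1 equiv), imidazole, DMF, 0 °C → rt; aqueous wash removes surplus 1
Reagents that add atoms: triisopropylsilyl chloride CC(C)[Si](Cl)(C(C)C)C(C)C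
Why: Statistical mono-silylation of a threefold-symmetric triol, in which the excess of water-soluble triol should suppress bis-silylation, and the bulky, non-coordinating TIPS ether later marks O5 and tolerates n-BuLi.

Step 2
Reactants: 2 5-(triisopropylsilyloxy)benzene-1,3-diol
Product: 3 1,3-bis(methoxymethoxy)-5-(triisopropylsilyloxy)benzene
Conditions: MOMCl (2.5 equiv), i-Pr2NEt, CH2Cl2, 0 °C → rt
Reagents that add atoms: chloromethyl methyl ether COCCl
Why: O-Alkylation of both phenols (MOM protection) under amine base should leave the aryl silyl ether untouched and installs the two ortho-directing acetals needed next.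

Step 3
Reactants: 3 1,3-bis(methoxymethoxy)-5-(triisopropylsilyloxy)benzene; 4 geranyl bromide
Product: 6 2-geranyl-1,3-bis(methoxymethoxy)-5-(triisopropylsilyloxy)benzene, via aryllithium 5 (not isolated)
Conditions: n-BuLi (1.1 equiv), THF, 0 °C, 1 h; then 4, −78 °C → rt
Reagents that add atoms: geranyl bromide (4) BrC/C=C(\C)CCC=C(C)C
Why: Directed ortho-metalation should remove the proton between the two chelating OMOM groups (the TIPS ether neither coordinates lithium nor leaves its neighbours accessible), and the aryllithium displaces bromide at the primary allylic carbon by SN2, so the (E)-geometry of the geranyl unit is carried over.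

Step 4
Reactants: 6 2-geranyl-1,3-bis(methoxymethoxy)-5-(triisopropylsilyloxy)benzene
Product: 7 2-geranyl-5-(triisopropylsilyloxy)benzene-1,3-diol
Conditions: HCl (cat., ca. 1% in MeOH), MeOH–THF, rt
Reagents that add atoms: none
Why: Acid-catalysed acetal exchange with methanol (MOM cleavage) should free both phenols, because aryl TIPS ethers are far more stable to dilute methanolic HCl than aryl MOM ethers and the trisubstituted alkenes should not be protonated at room temperature.

Step 5
Reactants: 7 2-geranyl-5-(triisopropylsilyloxy)benzene-1,3-diol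
Product: 8 2-geranyl-4-iodo-5-(triisopropylsilyloxy)benzene-1,3-diol
Conditions: I2 (1.0 equiv, slow addition), NaHCO3, THF–H2O (1:1), 0 °C, dark
Reagents that add atoms: iodine II
Why: Electrophilic aromatic iodination of a phloroglucinol-type phenoxide should be much faster than any reaction of iodine at the isolated alkenes, and because C4 and C6 are related by the mirror plane through C2 and C5 only one mono-iodide can form, with one equivalent of iodine at 0 °C limiting di-iodination.

Step 6
Reactants: 9 4-iodophenol
Product: 10 (4-iodophenoxy)triisopropylsilane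
Conditions: TIPSCl, imidazole, DMF, rt
Reagents that add atoms: triisopropylsilyl chloride CC(C)[Si](Cl)(C(C)C)C(C)C
Why: Standard silylation of a phenol, where TIPS is chosen over smaller silyl groups because the aryl ether must survive carbonate in methanol, diethylamine and carbonate in acetone later.

Step 7
Reactants: 10 (4-iodophenoxy)triisopropylsilane; 11 trimethylsilylacetylene
Product: 12 triisopropyl{4-[(trimethylsilyl)ethynyl]phenoxy}silane
Conditions: PdCl2(PPh3)2 (2 mol%), CuI (4 mol%), Et3N, THF, rt
Reagents that add atoms: trimethylsilylacetylene (11) C#C[Si](C)(C)C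
Why: Sonogashira coupling of an unhindered aryl iodide with a terminal alkyne is reliable at room temperature.

Step 8
Reactants: 12 triisopropyl{4-[(trimethylsilyl)ethynyl]phenoxy}silane
Product: 13 (4-ethynylphenoxy)triisopropylsilane
Conditions: K2CO3 (0.2 equiv), MeOH–THF, 0 °C → rt, short reaction time
Reagents that add atoms: none
Why: Methoxide-catalysed protodesilylation of the alkynyl–silicon bond is fast, while the hindered aryl TIPS ether should be inert over the short contact time.

Step 9
Reactants: 8 2-geranyl-4-iodo-5-(triisopropylsilyloxy)benzene-1,3-diol; 13 (4-ethynylphenoxy)triisopropylsilane; 14 carbon monoxide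
Product: 17 8-geranyl-7-hydroxy-5-(triisopropylsilyloxy)-2-[4-(triisopropylsilyloxy)phenyl]-4H-chromen-4-one, via ynone 15 (not isolated), via enaminone 16 (not isolated)
Conditions: PdCl2(PPh3)2 (5 mol%), CO (20 bar), Et2NH–THF (1:1), degassed, 70 °C
Reagents that add atoms: carbon monoxide (14) [C-]#[O+]
Why: CO and diethylamine reduce the divalent palladium precatalyst to zerovalent palladium, which inserts into the C4a–I bond of 8; CO insertion gives the aroyl–palladium complex, and amine-assisted, copper-free alkynylation with 13 followed by reductive elimination forms C4a–C4 and C4–C3 in ynone 15. Diethylamine then adds to the ynone to give enaminone 16, and the C8a hydroxyl attacks C2 and expels the amine, which forms O1–C2 and closes ring C by a net 6-endo-dig addition–elimination instead of the 5-exo closure to an aurone. The closest known reaction type is the palladium-catalysed carbonylative Sonogashira coupling of ortho-iodophenols with terminal alkynes with cyclisation to flavones in the same flask. No stereocentre is formed. The step needs carbonylative over direct alkynylation (20 bar CO, no copper), flavone over aurone (secondary amine) and closure through the oxygen next to C8, which the substrate secures because the other oxygen ortho to iodine is a TIPS ether and the second free hydroxyl is para to iodine. No allylic ether is present, so zerovalent palladium has no π-allyl pathway, and the trisubstituted alkenes of the C-geranyl chain are spectators.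

Step 10
Reactants: 17 8-geranyl-7-hydroxy-5-(triisopropylsilyloxy)-2-[4-(triisopropylsilyloxy)phenyl]-4H-chromen-4-one; 4 geranyl bromide
Product: 18 8-geranyl-7-(geranyloxy)-5-(triisopropylsilyloxy)-2-[4-(triisopropylsilyloxy)phenyl]-4H-chromen-4-one
Conditions: 4 (1.2 equiv), K2CO3, dry acetone, 40 °C
Reagents that add atoms: geranyl bromide (4) BrC/C=C(\C)CCC=C(C)C
Why: Williamson ether synthesis at the only free phenol (the acidic 7-hydroxyl of the flavone) proceeds by SN2 at the primary allylic bromide with retention of the (E)-geometry, and it is placed after the palladium step so that no allylic aryl ether is exposed to zerovalent palladium and amine.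

Step 11
Reactants: 18 8-geranyl-7-(geranyloxy)-5-(triisopropylsilyloxy)-2-[4-(triisopropylsilyloxy)phenyl]-4H-chromen-4-one
Product: 19 (2S)-8-geranyl-7-(geranyloxy)-5-(triisopropylsilyloxy)-2-[4-(triisopropylsilyloxy)phenyl]chroman-4-one
Conditions: Cu(OAc)2·H2O (5 mol%), (S)-DTBM-SEGPHOS (5.5 mol%), (EtO)2MeSiH (3 equiv), t-BuOH (2 equiv), toluene, 0 °C → rt; aq. NH4Cl
Reagents that add atoms: none
Why: Copper hydride-catalysed asymmetric conjugate reduction of the chromone enone, in which the bisphosphine-ligated monovalent copper hydride adds hydride to C2 on the face selected by the ligand to give (2S), t-BuOH protonates the copper enolate at C3 and the silane returns the copper alkoxide to the hydride, while isolated alkenes, the allylic aryl ether and the aryl silyl ethers should not be reduced.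

Step 12
Reactants: 19 (2S)-8-geranyl-7-(geranyloxy)-5-(triisopropylsilyloxy)-2-[4-(triisopropylsilyloxy)phenyl]chroman-4-one
Product: 20 (2S)-8-geranyl-7-(geranyloxy)-5-hydroxy-2-(4-hydroxyphenyl)chroman-4-one
Conditions: HF·pyridine, pyridine, THF, 0 °C → rt
Reagents that add atoms: none
Why: Fluoride cleavage of both aryl Si–O bonds under buffered, non-basic conditions should avoid the phenoxide-triggered ring opening (retro-oxa-Michael) that would racemise C2 and should leave the geranyl ether and the alkenes intact.

## Compound list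

1 | phloroglucinol (benzene-1,3,5-triol) | Oc1cc(O)cc(O)c1 | starting material
2 | 5-(triisopropylsilyloxy)benzene-1,3-diol | Oc1cc(O)cc(O[Si](C(C)C)(C(C)C)C(C)C)c1 | intermediate
3 | 1,3-bis(methoxymethoxy)-5-(triisopropylsilyloxy)benzene | COCOc1cc(OCOC)cc(O[Si](C(C)C)(C(C)C)C(C)C)c1 | intermediate
4 | geranyl bromide, (2E)-1-bromo-3,7-dimethylocta-2,6-diene | BrC/C=C(\C)CCC=C(C)C | starting material
5 | 2-lithio-1,3-bis(methoxymethoxy)-5-(triisopropylsilyloxy)benzene (aryllithium formed in the flask) | [Li]c1c(OCOC)cc(O[Si](C(C)C)(C(C)C)C(C)C)cc1OCOC | intermediate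
6 | 2-geranyl-1,3-bis(methoxymethoxy)-5-(triisopropylsilyloxy)benzene | COCOc1cc(O[Si](C(C)C)(C(C)C)C(C)C)cc(OCOC)c1C/C=C(\C)CCC=C(C)C | intermediate
7 | 2-geranyl-5-(triisopropylsilyloxy)benzene-1,3-diol | Oc1cc(O[Si](C(C)C)(C(C)C)C(C)C)cc(O)c1C/C=C(\C)CCC=C(C)C | intermediate
8 | 2-geranyl-4-iodo-5-(triisopropylsilyloxy)benzene-1,3-diol | Oc1cc(O[Si](C(C)C)(C(C)C)C(C)C)c(I)c(O)c1C/C=C(\C)CCC=C(C)C | intermediate
9 | 4-iodophenol | Oc1ccc(I)cc1 | starting material
10 | (4-iodophenoxy)triisopropylsilane | CC(C)[Si](Oc1ccc(I)cc1)(C(C)C)C(C)C | intermediate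
11 | trimethylsilylacetylene | C#C[Si](C)(C)C | starting material
12 | triisopropyl{4-[(trimethylsilyl)ethynyl]phenoxy}silane | CC(C)[Si](Oc1ccc(C#C[Si](C)(C)C)cc1)(C(C)C)C(C)C | intermediate
13 | (4-ethynylphenoxy)triisopropylsilane | C#Cc1ccc(O[Si](C(C)C)(C(C)C)C(C)C)cc1 | intermediate
14 | carbon monoxide | [C-]#[O+] | starting material
15 | 1-[3-geranyl-2,4-dihydroxy-6-(triisopropylsilyloxy)phenyl]-3-[4-(triisopropylsilyloxy)phenyl]prop-2-yn-1-one (ynone formed in the flask) | O=C(C#Cc1ccc(O[Si](C(C)C)(C(C)C)C(C)C)cc1)c1c(O)c(C/C=C(\C)CCC=C(C)C)c(O)cc1O[Si](C(C)C)(C(C)C)C(C)C | intermediate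
16 | 3-(diethylamino)-1-[3-geranyl-2,4-dihydroxy-6-(triisopropylsilyloxy)phenyl]-3-[4-(triisopropylsilyloxy)phenyl]prop-2-en-1-one (enaminone formed in the flask, enamine geometry not defined) | O=C(C=C(N(CC)CC)c1ccc(O[Si](C(C)C)(C(C)C)C(C)C)cc1)c1c(O)c(C/C=C(\C)CCC=C(C)C)c(O)cc1O[Si](C(C)C)(C(C)C)C(C)C | intermediate
17 | 8-geranyl-7-hydroxy-5-(triisopropylsilyloxy)-2-[4-(triisopropylsilyloxy)phenyl]-4H-chromen-4-one | O=c1cc(-c2ccc(O[Si](C(C)C)(C(C)C)C(C)C)cc2)oc2c(C/C=C(\C)CCC=C(C)C)c(O)cc(O[Si](C(C)C)(C(C)C)C(C)C)c12 | intermediate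
18 | 8-geranyl-7-(geranyloxy)-5-(triisopropylsilyloxy)-2-[4-(triisopropylsilyloxy)phenyl]-4H-chromen-4-one | O=c1cc(-c2ccc(O[Si](C(C)C)(C(C)C)C(C)C)cc2)oc2c(C/C=C(\C)CCC=C(C)C)c(OC/C=C(\C)CCC=C(C)C)cc(O[Si](C(C)C)(C(C)C)C(C)C)c12 | intermediate
19 | (2S)-8-geranyl-7-(geranyloxy)-5-(triisopropylsilyloxy)-2-[4-(triisopropylsilyloxy)phenyl]chroman-4-one | CC(C)=CCC/C(C)=C/COc1cc(O[Si](C(C)C)(C(C)C)C(C)C)c2c(c1C/C=C(\C)CCC=C(C)C)O[C@H](c1ccc(O[Si](C(C)C)(C(C)C)C(C)C)cc1)CC2=O | intermediate
20 | (2S)-8-geranyl-7-(geranyloxy)-5-hydroxy-2-(4-hydroxyphenyl)chroman-4-one (CNP0103685.1) | CC(C)=CCC/C(C)=C/COc1cc(O)c2c(c1C/C=C(\C)CCC=C(C)C)O[C@H](c1ccc(O)cc1)CC2=O | target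

## Step count and risk

Total step count: 12. Longest linear sequence: 9 (steps 1–5, then 9–12).

Steps most likely to fail:

Step 9 (key step). Oxidative addition at the doubly ortho-oxygenated, phenoxide-rich C–I bond may be slow, so that hydrodeiodination, direct alkynylation (ending in a 2-arylbenzofuran) or capture of the aroyl–palladium complex by diethylamine take over. The fallback sets out from 8 and returns at 17, and it separates the carbonylation from the ring closure. Acetylation of 8 (Ac2O, pyridine, DMAP, CH2Cl2) should give 2-geranyl-4-iodo-5-(triisopropylsilyloxy)-1,3-phenylene diacetate F1, a less electron-rich iodide without a free phenol. Carbonylative Sonogashira coupling of F1 with 13 under CO with PdCl2(PPh3)2 and the non-nucleophilic base Et3N in THF at room temperature should give the isolable 2-geranyl-4-{3-[4-(triisopropylsilyloxy)phenyl]prop-2-ynoyl}-5-(triisopropylsilyloxy)-1,3-phenylene diacetate F2. Diethylamine in THF–MeOH then cleaves both acetates by aminolysis, adds to the ynone and lets the freed C8a hydroxyl close ring C, which gives flavone 17.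

Step 11. Facial discrimination at the hindered, electron-rich flavone may be insufficient, or enantiopurity may be lost by reversible ring opening of the copper enolate to the 2'-hydroxychalcone. The fallback sets out from 18 and returns at 19, and it replaces asymmetric induction by kinetic resolution. Conjugate reduction of 18 with an achiral copper hydride (Cu(OAc)2·H2O, 1,2-bis(diphenylphosphino)benzene, (EtO)2MeSiH, t-BuOH, toluene) should give racemic 8-geranyl-7-(geranyloxy)-5-(triisopropylsilyloxy)-2-[4-(triisopropylsilyloxy)phenyl]chroman-4-one F3. Asymmetric transfer hydrogenation of F3 with RuCl(p-cymene)[(R,R)-TsDPEN] and HCO2H/Et3N in EtOAc, run to a little over half conversion, should reduce the (2R)-enantiomer to the cis-alcohol (2R,4R)-8-geranyl-7-(geranyloxy)-5-(triisopropylsilyloxy)-2-[4-(triisopropylsilyloxy)phenyl]chroman-4-ol F4. The unreacted (2S)-ketone 19 is separated from F4 by chromatography and carried into step 12.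

Step 5. A free hydroxyl flanking the geranyl chain may capture an iodonium ion formed at the C2'=C3' alkene (iodoetherification), or the ring may be iodinated twice. The fallback sets out from 6 and returns at 8, and it iodinates a phenol whose hydroxyl is para to the geranyl group. Desilylation of 6 (HF·pyridine, pyridine, THF) should give 4-geranyl-3,5-bis(methoxymethoxy)phenol F5. Its para position is blocked and both oxygens next to the geranyl chain are capped, so iodination (I2, NaHCO3, THF–H2O, 0 °C) can only occur ortho to the hydroxyl and should give 4-geranyl-2-iodo-3,5-bis(methoxymethoxy)phenol F6. Silylation (TIPSCl, imidazole, DMF) should give [4-geranyl-2-iodo-3,5-bis(methoxymethoxy)phenoxy]triisopropylsilane F7, and methanolic HCl as in step 4 removes both MOM groups to give 8.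

## Further compounds

F1 | step 9 | 2-geranyl-4-iodo-5-(triisopropylsilyloxy)-1,3-phenylene diacetate | CC(=O)Oc1cc(O[Si](C(C)C)(C(C)C)C(C)C)c(I)c(OC(C)=O)c1C/C=C(\C)CCC=C(C)C
F2 | step 9 | 2-geranyl-4-{3-[4-(triisopropylsilyloxy)phenyl]prop-2-ynoyl}-5-(triisopropylsilyloxy)-1,3-phenylene diacetate | CC(=O)Oc1cc(O[Si](C(C)C)(C(C)C)C(C)C)c(C(=O)C#Cc2ccc(O[Si](C(C)C)(C(C)C)C(C)C)cc2)c(OC(C)=O)c1C/C=C(\C)CCC=C(C)C
F3 | step 11 | racemic 8-geranyl-7-(geranyloxy)-5-(triisopropylsilyloxy)-2-[4-(triisopropylsilyloxy)phenyl]chroman-4-one | CC(C)=CCC/C(C)=C/COc1cc(O[Si](C(C)C)(C(C)C)C(C)C)c2c(c1C/C=C(\C)CCC=C(C)C)OC(c1ccc(O[Si](C(C)C)(C(C)C)C(C)C)cc1)CC2=O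
F4 | step 11 | (2R,4R)-8-geranyl-7-(geranyloxy)-5-(triisopropylsilyloxy)-2-[4-(triisopropylsilyloxy)phenyl]chroman-4-ol | CC(C)=CCC/C(C)=C/COc1cc(O[Si](C(C)C)(C(C)C)C(C)C)c2c(c1C/C=C(\C)CCC=C(C)C)O[C@@H](c1ccc(O[Si](C(C)C)(C(C)C)C(C)C)cc1)C[C@H]2O
F5 | step 5 | 4-geranyl-3,5-bis(methoxymethoxy)phenol | COCOc1cc(O)cc(OCOC)c1C/C=C(\C)CCC=C(C)C
F6 | step 5 | 4-geranyl-2-iodo-3,5-bis(methoxymethoxy)phenol | COCOc1cc(O)c(I)c(OCOC)c1C/C=C(\C)CCC=C(C)C
F7 | step 5 | [4-geranyl-2-iodo-3,5-bis(methoxymethoxy)phenoxy]triisopropylsilane | COCOc1cc(O[Si](C(C)C)(C(C)C)C(C)C)c(I)c(OCOC)c1C/C=C(\C)CCC=C(C)C
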